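**Plan**
- Late cuts: the O1–C2 bond of the dihydrofuran ring (palladium-catalysed asymmetric allylic etherification) and the C3–C3a bond (C-alkylation of the one free ring carbon of a mono-prenylated acylphloroglucinol); the tertiary alcohol is traced back to an isopropenyl group.
- Core cut: the benzene ring (ring A) carries oxygen on the alternate carbons C7a, C6 and C4 and the 3-arylpropanoyl group on C7, the folding pattern of a tetraketide. It is therefore opened at C7–C7a to a 3,5,7-triketo ester whose chain carbon C4 already holds the prenyl group found on C5.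
- Chain cuts: C6–C7 of the triketo ester (ester acylation of a trianion) and the C4–prenyl bond (alkylation of methyl 3,5-dioxohexanoate, itself made from dehydroacetic acid).
- Forward order: chain (steps 1–3), benzene ring by Claisen closure (step 4), E-configured C5 allylic carbonate side chain on the future C3a (steps 5–7), para-silylation (step 8), dihydrofuran ring (step 9), hydration and desilylation (steps 10–11).
- Stereochemistry: the only stereocentre, C2 (S), is set in step 9 by the chiral diphosphine on palladium; the E geometry this step needs is fixed in the bromide reagent and carried through an SN2 alkylation.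

Key step: step 4

Remark: ring positions of the target are given in 2,3-dihydro-1-benzofuran numbering; positions of the open-chain precursors count from the ester carbon C1.
Remark (assumption): the (S,S)-ligand is taken to deliver the 2S product, by analogy with cyclisations of simpler (E)-4-(2-hydroxyaryl)-2-methylbut-2-enyl carbonates; the substrate is achiral, so the (R,R)-ligand would be used if a first run showed the opposite sense.
Remark (assumption): ethyl (E)-4-bromo-2-methylbut-2-enoate is taken as a commercial, geometrically pure E ester.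

**Step 1**
Reactants: 1 dehydroacetic acid
Product: 3 methyl 3,5-dioxohexanoate, via methyl 2-acetyl-3,5-dioxohexanoate 2 (not isolated)
Conditions: Mg(OMe)2 (2.2 equiv), MeOH, reflux; then cold aq. HCl
Reagents that add atoms: methanol, CO (supplied as Mg(OMe)2 in methanol)
Why: Methoxide opens the pyranone lactone and the magnesium-chelated 2-acetyl diketo ester then loses its acetyl group as methyl acetate by retro-Claisen cleavage (lactone methanolysis followed by deacetylation), a standard entry to this diketo ester.

**Step 2**
Reactants: 3 methyl 3,5-dioxohexanoate; 4 prenyl bromide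
Product: 5 methyl 4-(3-methylbut-2-en-1-yl)-3,5-dioxohexanoate
Conditions: K2CO3 (1.1 equiv), 4 (1.0 equiv), acetone, rt
Reagents that add atoms: none
Why: C4, flanked by two ketones, is the most acidic carbon, so the monoenolate formed with carbonate is alkylated there by the reactive allylic bromide (C-alkylation of a β-diketone), while one equivalent of bromide and the lower acidity of the product limit a second alkylation.

**Step 3**
Reactants: 5 methyl 4-(3-methylbut-2-en-1-yl)-3,5-dioxohexanoate; 6 methyl 3-(4-methoxyphenyl)propanoate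
Product: 7 methyl 9-(4-methoxyphenyl)-4-(3-methylbut-2-en-1-yl)-3,5,7-trioxononanoate
Conditions: 5 (2.0 equiv), LiN(i-Pr)2 (6.0 equiv), THF, −78 → 0 °C; 6 (1.0 equiv), 0 °C; then cold aq. HCl; crude product used directly
Reagents that add atoms: none
Why: Three equivalents of amide base per diketo ester remove the C4, C2 and finally the terminal C6 protons, and the trianion reacts through this last-formed, most basic carbanion with the ester carbonyl of 6 (Claisen-type acylation of a polyanion), the second equivalent of trianion serving as base for the more acidic product.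

**Step 4**
Reactants: 7 methyl 9-(4-methoxyphenyl)-4-(3-methylbut-2-en-1-yl)-3,5,7-trioxononanoate
Product: 9 1-[2,4,6-trihydroxy-3-(3-methylbut-2-en-1-yl)phenyl]-3-(4-methoxyphenyl)propan-1-one, via 2-[3-(4-methoxyphenyl)propanoyl]-4-(3-methylbut-2-en-1-yl)cyclohexane-1,3,5-trione 8 (not isolated)
Conditions: Mg(OMe)2 (3 equiv), MeOH, rt → reflux; then aq. HCl
Reagents that add atoms: none
Why: In methanolic Mg(OMe)2 the chain sits as a magnesium-chelated polyenolate whose C6 carbon, the methylene between the C5 and C7 carbonyls, attacks the ester carbonyl C1; methoxide leaves and the cyclic triketone 8 enolises at once to the aromatic triol 9. The closest known reaction type is the intramolecular Claisen (Dieckmann-type) condensation by which 3,5,7-triketo esters are aromatised to acylphloroglucinols under base or magnesium alkoxide. The benzene ring closes in a 6-exo-trig mode, the attacked carbonyl oxygen ending outside the new ring, and the bond formed is the later C7–C7a bond. No stereocentre is created. The step needs Claisen closure to win over the aldol mode (C2 onto the C7 ketone, leading to a resorcylate) and over lactonisation to a pyranone; the ester in place of the free acid, chelation of the C5/C7 diketone by magnesium, which keeps C7 enolised and thus a poor electrophile, and methanol as solvent, which reopens any pyranone, are what secure it. Since the prenyl and acyl groups are fixed on the chain, they can only end on C5 and C7, and O-prenylation or multiple prenylation of a phloroglucinol cannot arise.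

**Step 5**
Reactants: 10 ethyl (E)-4-bromo-2-methylbut-2-enoate
Product: 11 (E)-4-bromo-2-methylbut-2-en-1-ol
Conditions: i-Bu2AlH (2.2 equiv), CH2Cl2, −78 °C; aq. potassium sodium tartrate
Reagents that add atoms: none
Why: i-Bu2AlH reduces the conjugated ester to the primary allylic alcohol by two 1,2-hydride additions at low temperature (ester reduction), which leaves the allylic bromide and the E geometry of the trisubstituted alkene intact.

**Step 6**
Reactants: 11 (E)-4-bromo-2-methylbut-2-en-1-ol
Product: 12 (E)-4-bromo-2-methylbut-2-en-1-yl methyl carbonate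
Conditions: ClCO2Me (1.2 equiv), pyridine (1.5 equiv), CH2Cl2, −10 °C
Reagents that add atoms: methyl chloroformate, COC(=O)Cl
Why: Acylation of the primary alcohol by the chloroformate in the presence of pyridine (carbonate formation) is fast at −10 °C, a temperature at which quaternisation of the allylic bromide by pyridine should not compete.

**Step 7**
Reactants: 9 1-[2,4,6-trihydroxy-3-(3-methylbut-2-en-1-yl)phenyl]-3-(4-methoxyphenyl)propan-1-one; 12 (E)-4-bromo-2-methylbut-2-en-1-yl methyl carbonate
Product: 13 1-[2,4,6-trihydroxy-3-{(E)-4-[(methoxycarbonyl)oxy]-3-methylbut-2-en-1-yl}-5-(3-methylbut-2-en-1-yl)phenyl]-3-(4-methoxyphenyl)propan-1-one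
Conditions: DBU (1.0 equiv), THF, 0 °C; then 12 (1.0 equiv), 0 °C → rt
Reagents that add atoms: none
Why: The DBU salt of 9 is a vinylogous enolate whose only unsubstituted ring carbon, between the para hydroxyl and an ortho hydroxyl, displaces the primary allylic bromide by SN2 and re-aromatises (classical C-alkylation of an acylphloroglucinol with an allylic bromide), so the E alkene of 12 is carried over unchanged and the carbonate is left alone by the fully protonated amidine base.

**Step 8**
Reactants: 13 1-[2,4,6-trihydroxy-3-{(E)-4-[(methoxycarbonyl)oxy]-3-methylbut-2-en-1-yl}-5-(3-methylbut-2-en-1-yl)phenyl]-3-(4-methoxyphenyl)propan-1-one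
Product: 14 1-[4-(tert-butyldimethylsilyloxy)-2,6-dihydroxy-3-{(E)-4-[(methoxycarbonyl)oxy]-3-methylbut-2-en-1-yl}-5-(3-methylbut-2-en-1-yl)phenyl]-3-(4-methoxyphenyl)propan-1-one
Conditions: t-BuMe2SiCl (1.05 equiv), imidazole (2 equiv), DMF, 0 °C
Reagents that add atoms: tert-butyldimethylsilyl chloride, CC(C)(C)[Si](C)(C)Cl
Why: The hydroxyl para to the ketone is the most acidic and cannot hydrogen-bond to the carbonyl, so one equivalent of silyl chloride should silylate it in preference to the two ortho hydroxyls that flank the carbonyl (regioselective phenol silylation), which leaves only the hydroxyl between the acyl group and the new side chain able to close the furan ring.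

**Step 9**
Reactants: 14 1-[4-(tert-butyldimethylsilyloxy)-2,6-dihydroxy-3-{(E)-4-[(methoxycarbonyl)oxy]-3-methylbut-2-en-1-yl}-5-(3-methylbut-2-en-1-yl)phenyl]-3-(4-methoxyphenyl)propan-1-one
Product: 15 1-[(2S)-4-(tert-butyldimethylsilyloxy)-6-hydroxy-5-(3-methylbut-2-en-1-yl)-2-(prop-1-en-2-yl)-2,3-dihydro-1-benzofuran-7-yl]-3-(4-methoxyphenyl)propan-1-one
Conditions: Pd2(dba)3·CHCl3 (2.5 mol %), (S,S)-DACH-phenyl diphosphine ligand, N,N'-[(1S,2S)-cyclohexane-1,2-diyl]bis[2-(diphenylphosphanyl)benzamide] (7.5 mol %), AcOH (1 equiv), CH2Cl2, rt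
Reagents that add atoms: none
Why: Zerovalent palladium ionises the allylic carbonate with loss of CO2 and methoxide to a 1-substituted 2-methyl-π-allyl complex, whose two diastereomeric forms interconvert through the unsubstituted terminus (acetic acid helps) before the adjacent phenoxide attacks the internal allyl carbon in a 5-exo ring closure inside the chiral pocket of the (S,S)-diphosphine (intramolecular asymmetric Tsuji–Trost allylic etherification, known for (E)-4-(2-hydroxyaryl)-2-methylbut-2-enyl carbonates), so that the ligand sets the new C2 centre as S.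

**Step 10**
Reactants: 15 1-[(2S)-4-(tert-butyldimethylsilyloxy)-6-hydroxy-5-(3-methylbut-2-en-1-yl)-2-(prop-1-en-2-yl)-2,3-dihydro-1-benzofuran-7-yl]-3-(4-methoxyphenyl)propan-1-one
Product: 16 1-[(2S)-4-(tert-butyldimethylsilyloxy)-6-hydroxy-2-(2-hydroxypropan-2-yl)-5-(3-methylbut-2-en-1-yl)-2,3-dihydro-1-benzofuran-7-yl]-3-(4-methoxyphenyl)propan-1-one
Conditions: Co(acac)2 (20 mol %), PhSiH3 (2 equiv), O2 (1 atm), THF, rt
Reagents that add atoms: dioxygen, O=O
Why: Under Mukaiyama hydration conditions a cobalt hydride formed from Co(acac)2 and PhSiH3 delivers a hydrogen atom to the unhindered CH2 terminus of the 1,1-disubstituted alkene and the tertiary radical is trapped by O2 and reduced to the tertiary alcohol, while the trisubstituted prenyl alkene, whose hydrogen-accepting carbon is substituted, is expected to react more slowly and C2 is not involved.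

**Step 11**
Reactants: 16 1-[(2S)-4-(tert-butyldimethylsilyloxy)-6-hydroxy-2-(2-hydroxypropan-2-yl)-5-(3-methylbut-2-en-1-yl)-2,3-dihydro-1-benzofuran-7-yl]-3-(4-methoxyphenyl)propan-1-one
Product: 17 1-[(2S)-4,6-dihydroxy-2-(2-hydroxypropan-2-yl)-5-(3-methylbut-2-en-1-yl)-2,3-dihydro-1-benzofuran-7-yl]-3-(4-methoxyphenyl)propan-1-one
Conditions: Bu4NF (1.1 equiv), AcOH (1.1 equiv), THF, 0 °C
Reagents that add atoms: none
Why: Fluoride attacks silicon and releases the phenol (silyl ether cleavage), and buffering with acetic acid keeps the medium mild enough for the prenyl group, the tertiary alcohol and the C2 stereocentre to remain untouched.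

**Compound list**
1 | dehydroacetic acid | CC(=O)C1=C(O)C=C(C)OC1=O | starting material
2 | methyl 2-acetyl-3,5-dioxohexanoate | COC(=O)C(C(C)=O)C(=O)CC(C)=O | intermediate, not isolated
3 | methyl 3,5-dioxohexanoate | COC(=O)CC(=O)CC(C)=O | intermediate
4 | prenyl bromide (1-bromo-3-methylbut-2-ene) | CC(C)=CCBr | starting material
5 | methyl 4-(3-methylbut-2-en-1-yl)-3,5-dioxohexanoate | COC(=O)CC(=O)C(CC=C(C)C)C(C)=O | intermediate
6 | methyl 3-(4-methoxyphenyl)propanoate | COC(=O)CCc1ccc(OC)cc1 | starting material
7 | methyl 9-(4-methoxyphenyl)-4-(3-methylbut-2-en-1-yl)-3,5,7-trioxononanoate | COC(=O)CC(=O)C(CC=C(C)C)C(=O)CC(=O)CCc1ccc(OC)cc1 | intermediate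
8 | 2-[3-(4-methoxyphenyl)propanoyl]-4-(3-methylbut-2-en-1-yl)cyclohexane-1,3,5-trione | COc1ccc(CCC(=O)C2C(=O)CC(=O)C(CC=C(C)C)C2=O)cc1 | intermediate, not isolated
9 | 1-[2,4,6-trihydroxy-3-(3-methylbut-2-en-1-yl)phenyl]-3-(4-methoxyphenyl)propan-1-one | COc1ccc(CCC(=O)c2c(O)cc(O)c(CC=C(C)C)c2O)cc1 | intermediate
10 | ethyl (E)-4-bromo-2-methylbut-2-enoate | CCOC(=O)/C(C)=C/CBr | starting material
11 | (E)-4-bromo-2-methylbut-2-en-1-ol | OC/C(C)=C/CBr | intermediate
12 | (E)-4-bromo-2-methylbut-2-en-1-yl methyl carbonate | COC(=O)OC/C(C)=C/CBr | intermediate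
13 | 1-[2,4,6-trihydroxy-3-{(E)-4-[(methoxycarbonyl)oxy]-3-methylbut-2-en-1-yl}-5-(3-methylbut-2-en-1-yl)phenyl]-3-(4-methoxyphenyl)propan-1-one | COc1ccc(CCC(=O)c2c(O)c(C/C=C(\C)COC(=O)OC)c(O)c(CC=C(C)C)c2O)cc1 | intermediate
14 | 1-[4-(tert-butyldimethylsilyloxy)-2,6-dihydroxy-3-{(E)-4-[(methoxycarbonyl)oxy]-3-methylbut-2-en-1-yl}-5-(3-methylbut-2-en-1-yl)phenyl]-3-(4-methoxyphenyl)propan-1-one | COc1ccc(CCC(=O)c2c(O)c(C/C=C(\C)COC(=O)OC)c(O[Si](C)(C)C(C)(C)C)c(CC=C(C)C)c2O)cc1 | intermediate
15 | 1-[(2S)-4-(tert-butyldimethylsilyloxy)-6-hydroxy-5-(3-methylbut-2-en-1-yl)-2-(prop-1-en-2-yl)-2,3-dihydro-1-benzofuran-7-yl]-3-(4-methoxyphenyl)propan-1-one | COc1ccc(CCC(=O)c2c(O)c(CC=C(C)C)c(O[Si](C)(C)C(C)(C)C)c3c2O[C@H](C(C)=C)C3)cc1 | intermediate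
16 | 1-[(2S)-4-(tert-butyldimethylsilyloxy)-6-hydroxy-2-(2-hydroxypropan-2-yl)-5-(3-methylbut-2-en-1-yl)-2,3-dihydro-1-benzofuran-7-yl]-3-(4-methoxyphenyl)propan-1-one | COc1ccc(CCC(=O)c2c(O)c(CC=C(C)C)c(O[Si](C)(C)C(C)(C)C)c3c2O[C@H](C(C)(C)O)C3)cc1 | intermediate
17 | 1-[(2S)-4,6-dihydroxy-2-(2-hydroxypropan-2-yl)-5-(3-methylbut-2-en-1-yl)-2,3-dihydro-1-benzofuran-7-yl]-3-(4-methoxyphenyl)propan-1-one | COc1ccc(CCC(=O)c2c(O)c(CC=C(C)C)c(O)c3c2O[C@H](C(C)(C)O)C3)cc1 | target

**Step count**
Total: 11 steps. Longest linear sequence: 9 steps (steps 1–4 and 7–11, from dehydroacetic acid); steps 5–6 make the side-chain reagent and converge at step 7.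

**Steps most likely to fail**

Step 3. The trianion may be consumed by proton transfer from the enolisable ester and from the product, or the third deprotonation of the branched diketo ester may stay incomplete, so that little C6 acylation occurs. The fallback masks the ester and the C3 enol in a pyranone so that only a dianion is needed. It sets out from 5, which is cyclised with loss of methanol (DBU, toluene, reflux) to 4-hydroxy-6-methyl-5-(3-methylbut-2-en-1-yl)-2H-pyran-2-one F1. The dianion of F1 (LiN(i-Pr)2, 3 equiv, THF, −78 °C) should be acylated at the 6-methyl group by 6 to give 4-hydroxy-6-[4-(4-methoxyphenyl)-2-oxobutyl]-5-(3-methylbut-2-en-1-yl)-2H-pyran-2-one F2. Methanolysis of the lactone of F2 with Mg(OMe)2 in MeOH regenerates the open-chain ester in the flask, so the route is rejoined at 7, and the same medium carries it on to 9 as in step 4.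

Step 7. O-alkylation and a second, dearomatising alkylation at the prenyl-bearing ring carbon may compete with the wanted C-alkylation. The fallback replaces the base-mediated SN2 reaction by a neutral palladium-catalysed allylation. It sets out from 9, whose para hydroxyl is silylated first (t-BuMe2SiCl, imidazole, DMF) to 1-[4-(tert-butyldimethylsilyloxy)-2,6-dihydroxy-3-(3-methylbut-2-en-1-yl)phenyl]-3-(4-methoxyphenyl)propan-1-one F3. Treatment of F3 with 2-methyl-2-vinyloxirane and Pd(PPh3)4 in THF should proceed by opening of the vinyl epoxide with zerovalent palladium to a π-allyl alkoxide, which deprotonates the phenol; O-allyl ethers re-ionise, so the C-allylated arene should accumulate. After removal of any Z isomer this gives 1-[4-(tert-butyldimethylsilyloxy)-2,6-dihydroxy-3-[(E)-4-hydroxy-3-methylbut-2-en-1-yl]-5-(3-methylbut-2-en-1-yl)phenyl]-3-(4-methoxyphenyl)propan-1-one F4. Methyl chloroformate and pyridine at −20 °C then convert the primary alcohol of F4 into the carbonate, and the route is rejoined at 14.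

Step 10. Hydrogen-atom transfer to the prenyl alkene may compete and lead to hydration of both alkenes, and the free phenol may be oxidised under the aerobic radical conditions. The fallback changes from radical to electrophilic hydration, where steric access decides and a 1,1-disubstituted alkene reacts faster than a trisubstituted one. It sets out from 15, which with Hg(OAc)2 in THF–H2O at 0 °C should give the organomercurial 1-[(2S)-2-[1-(acetoxymercurio)-2-hydroxypropan-2-yl]-4-(tert-butyldimethylsilyloxy)-6-hydroxy-5-(3-methylbut-2-en-1-yl)-2,3-dihydro-1-benzofuran-7-yl]-3-(4-methoxyphenyl)propan-1-one F5 (both epimers at the carbinol carbon). Reductive demercuration of F5 with NaBH4 in aqueous NaOH at 0 °C replaces mercury by hydrogen, and the route is rejoined at 16.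

**Further compounds**
F1 | step 3 | 4-hydroxy-6-methyl-5-(3-methylbut-2-en-1-yl)-2H-pyran-2-one | CC1=C(CC=C(C)C)C(O)=CC(=O)O1
F2 | step 3 | 4-hydroxy-6-[4-(4-methoxyphenyl)-2-oxobutyl]-5-(3-methylbut-2-en-1-yl)-2H-pyran-2-one | COc1ccc(CCC(=O)CC2=C(CC=C(C)C)C(O)=CC(=O)O2)cc1
F3 | step 7 | 1-[4-(tert-butyldimethylsilyloxy)-2,6-dihydroxy-3-(3-methylbut-2-en-1-yl)phenyl]-3-(4-methoxyphenyl)propan-1-one | COc1ccc(CCC(=O)c2c(O)cc(O[Si](C)(C)C(C)(C)C)c(CC=C(C)C)c2O)cc1
F4 | step 7 | 1-[4-(tert-butyldimethylsilyloxy)-2,6-dihydroxy-3-[(E)-4-hydroxy-3-methylbut-2-en-1-yl]-5-(3-methylbut-2-en-1-yl)phenyl]-3-(4-methoxyphenyl)propan-1-one | COc1ccc(CCC(=O)c2c(O)c(C/C=C(\C)CO)c(O[Si](C)(C)C(C)(C)C)c(CC=C(C)C)c2O)cc1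
F5 | step 10 | 1-[(2S)-2-[1-(acetoxymercurio)-2-hydroxypropan-2-yl]-4-(tert-butyldimethylsilyloxy)-6-hydroxy-5-(3-methylbut-2-en-1-yl)-2,3-dihydro-1-benzofuran-7-yl]-3-(4-methoxyphenyl)propan-1-one | COc1ccc(CCC(=O)c2c(O)c(CC=C(C)C)c(O[Si](C)(C)C(C)(C)C)c3c2O[C@H](C(C)(O)C[Hg]OC(C)=O)C3)cc1
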